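**Retrosynthetic overview**

1. Ring numbering used throughout: C1 (CH bearing the CH2O arm), C2 (methyl-bearing alkene carbon), C3 (=CH), C4 (CH2), C5 (CH–O), C6 (CMe2). The strategy rests on C1 being both α to the arm carbon, which can be carried as a carboxylate, and bonded to vinylic C2, so the C1–C2 ring bond is cut to an ester enolate and a vinyl iodide.
2. Endgame disconnections: the C5–O acyl bond to (R)-2-methylbutanoic acid, and the aryl–O–CH2 ether to umbelliferone and the primary alcohol obtained from the C1 ester.
3. Only one ring is formed in the route: the cyclohexene, closed at C1–C2 by palladium-catalysed intramolecular enolate alkenylation of the acyclic Z iodo ester 11. The coumarin arrives intact with umbelliferone.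
4. Iodo ester 11 comes from aldehyde ester 5 (isobutyraldehyde enamine plus tert-butyl bromoacetate, which sets up quaternary C6) by Brown allylation (C5 stereocenter), silylation, ozonolysis and α-iodoethylidene Wittig olefination.

Key step: step 6

Remark: (+)-Ipc2B(allyl) means the B-allyldiisopinocampheylborane made from (−)-α-pinene, taken as its salt-free pentane solution.

**Route**

Step 1
Reactants: 1 isobutyraldehyde; 2 tert-butyl bromoacetate
Product: 5 tert-butyl 3,3-dimethyl-4-oxobutanoate, via enamine 3 (not isolated), via iminium bromide 4 (not isolated)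
Conditions: pyrrolidine, K2CO3, Et2O, 0 °C → rt, filter, concentrate; 2, MeCN, reflux; H2O, 60 °C
Reagents that add atoms: water, O
Why: Stork enamine alkylation: the enamine of the α,α-disubstituted aldehyde is alkylated on carbon by the reactive α-bromo ester, which builds the quaternary carbon (future C6), and hydrolysis of the iminium salt returns an aldehyde with no α-hydrogen, so neither a second alkylation nor self-condensation can follow.

Step 2
Reactants: 5 tert-butyl 3,3-dimethyl-4-oxobutanoate
Product: 7 tert-butyl (4R)-4-hydroxy-3,3-dimethylhept-6-enoate, via borinate 6 (not isolated)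
Conditions: (+)-Ipc2B(allyl), Et2O, −100 → −78 °C; then pH 7 phosphate buffer, MeOH, 30% H2O2, 0 °C → rt
Reagents that add atoms: (+)-B-allyldiisopinocampheylborane, C=CCB([C@H]1C[C@H]2C[C@@H]([C@@H]1C)C2(C)C)[C@H]1C[C@H]2C[C@@H]([C@@H]1C)C2(C)C
Why: Brown allylboration through a closed chair six-membered transition state: the isopinocampheyl groups of the (−)-α-pinene-derived reagent send allyl to the Re face of the α-quaternary aldehyde, which should give the (4R) carbinol (future C5), the tert-butyl ester is inert to the borane, and the buffered oxidative work-up keeps the γ-hydroxy ester from lactonising (7 is silylated without storage).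

Step 3
Reactants: 7 tert-butyl (4R)-4-hydroxy-3,3-dimethylhept-6-enoate
Product: 8 tert-butyl (4R)-4-(tert-butyldimethylsilyloxy)-3,3-dimethylhept-6-enoate
Conditions: TBSOTf (1.2 equiv), 2,6-lutidine, CH2Cl2, −78 → 0 °C
Reagents that add atoms: tert-butyldimethylsilyl trifluoromethanesulfonate, CC(C)(C)[Si](C)(C)OS(=O)(=O)C(F)(F)F
Why: Silyl ether formation on a hindered neopentylic secondary alcohol needs the silyl triflate with a hindered pyridine base, and the low temperature and small excess keep the tert-butyl ester from being attacked; the stereocenter is not involved.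

Step 4
Reactants: 8 tert-butyl (4R)-4-(tert-butyldimethylsilyloxy)-3,3-dimethylhept-6-enoate
Product: 10 tert-butyl (4R)-4-(tert-butyldimethylsilyloxy)-3,3-dimethyl-6-oxohexanoate, via ozonide 9 (not isolated)
Conditions: O3, CH2Cl2, −78 °C; then PPh3, −78 °C → rt
Reagents that add atoms: ozone, [O-][O+]=O
Why: Ozonolysis of the monosubstituted alkene with reductive work-up (phosphine reduction of the ozonide) gives the aldehyde, and the ester and silyl ether are inert to ozone at low temperature.

Step 5
Reactants: 10 tert-butyl (4R)-4-(tert-butyldimethylsilyloxy)-3,3-dimethyl-6-oxohexanoate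
Product: 11 tert-butyl (4R,6Z)-4-(tert-butyldimethylsilyloxy)-7-iodo-3,3-dimethyloct-6-enoate
Conditions: EtPPh3I, n-BuLi, THF, rt; I2, −78 °C; NaN(SiMe3)2, −20 °C; then 10, −78 °C → rt
Reagents that add atoms: ethyltriphenylphosphonium iodide, CC[P+](c1ccccc1)(c1ccccc1)c1ccccc1.[I-]; iodine, II
Why: Wittig olefination with the α-iodo ylide Ph3P=C(I)CH3 (Stork–Zhao-type olefination) under kinetic conditions passes through the cis oxaphosphetane and should place iodine cis to the chain (Z), the geometry the ring closure needs, while fast carbonyl addition at −78 °C outruns enolisation of the β-silyloxy aldehyde.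

Step 6
Reactants: 11 tert-butyl (4R,6Z)-4-(tert-butyldimethylsilyloxy)-7-iodo-3,3-dimethyloct-6-enoate
Product: 14 tert-butyl (1S,5R)-5-(tert-butyldimethylsilyloxy)-2,6,6-trimethylcyclohex-2-ene-1-carboxylate, via lithium enolate 12 (not isolated), via lithium dienolate 13 (not isolated)
Conditions: Pd2(dba)3 (2.5 mol %), P(t-Bu)3 (10 mol %), LiN(SiMe3)2 (2.5 equiv), toluene, 0 °C → rt; then AcOH, THF, −78 °C
Reagents that add atoms: none
Why: Palladium-catalysed intramolecular α-alkenylation of an ester enolate, a known reaction type closely related to ester enolate α-arylation: zerovalent palladium inserts into the vinyl C–I bond with retention, lithium enolate 12 replaces iodide to give a C-bound divalent palladium enolate, and reductive elimination forms C1–C2. The six-membered carbocycle closes by this reductive elimination from a seven-membered palladacycle, with the enolate double bond exocyclic and the vinyl double bond endocyclic to the new ring; the Z geometry holds palladium cis to the tether and leaves C2=C3 as the only possible alkene position. The palladium-bound carbon is flanked by quaternary C6 and the carbonyl, so β-hydride elimination is excluded, and the tert-butyl ester resists Claisen condensation. The new stereocenter C1 is not fixed in the coupling: the α-alkenyl ester is more acidic than 11 and is converted by the second equivalent of base into dienolate 13, so C1 is set at the cold quench. Kinetic protonation of 13 takes place at the α-carbon, which keeps the alkene at C2=C3, and should come from the face opposite the C5 silyloxy group and the pseudoaxial C6 methyl, giving the cis, diequatorial (1S,5R) ester. The step thus needs α- over γ-protonation, secured by the kinetic quench, and cis over trans facial selectivity, for which the C5 and C6 substituents provide the bias.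

Step 7
Reactants: 14 tert-butyl (1S,5R)-5-(tert-butyldimethylsilyloxy)-2,6,6-trimethylcyclohex-2-ene-1-carboxylate
Product: 15 [(1S,5R)-5-(tert-butyldimethylsilyloxy)-2,6,6-trimethylcyclohex-2-en-1-yl]methanol
Conditions: LiAlH4, THF, 0 °C → reflux; H2O, aq. NaOH work-up
Reagents that add atoms: none
Why: Hydride reduction of the hindered tert-butyl ester to the primary alcohol with LiAlH4 leaves the silyl ether and the trisubstituted alkene untouched, and once the carbonyl is gone C1 can no longer epimerise.

Step 8
Reactants: 15 [(1S,5R)-5-(tert-butyldimethylsilyloxy)-2,6,6-trimethylcyclohex-2-en-1-yl]methanol; 16 umbelliferone (7-hydroxy-2H-chromen-2-one)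
Product: 17 7-{[(1S,5R)-5-(tert-butyldimethylsilyloxy)-2,6,6-trimethylcyclohex-2-en-1-yl]methoxy}-2H-chromen-2-one
Conditions: PPh3, DIAD, THF, 0 °C → 45 °C
Reagents that add atoms: none
Why: Mitsunobu etherification: the acidic phenol of umbelliferone displaces the oxyphosphonium of the primary alcohol in an SN2 step at the CH2 carbon, so no stereocenter is touched and the coumarin lactone sees no strong base.

Step 9
Reactants: 17 7-{[(1S,5R)-5-(tert-butyldimethylsilyloxy)-2,6,6-trimethylcyclohex-2-en-1-yl]methoxy}-2H-chromen-2-one
Product: 18 7-{[(1S,5R)-5-hydroxy-2,6,6-trimethylcyclohex-2-en-1-yl]methoxy}-2H-chromen-2-one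
Conditions: Bu4NF, THF, rt → 45 °C
Reagents that add atoms: none
Why: Fluoride-induced silyl ether cleavage, driven by Si–F bond formation, frees the C5 hydroxyl with retention, and the aryl ether, the coumarin and the alkene are stable to these conditions.

Step 10
Reactants: 18 7-{[(1S,5R)-5-hydroxy-2,6,6-trimethylcyclohex-2-en-1-yl]methoxy}-2H-chromen-2-one; 19 (R)-2-methylbutanoic acid
Product: 20 (1R,5S)-4,6,6-trimethyl-5-{[(2-oxo-2H-chromen-7-yl)oxy]methyl}cyclohex-3-en-1-yl (2R)-2-methylbutanoate (target; C5 R and C1 S in the ring numbering of the overview)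
Conditions: DCC, DMAP (0.2 equiv), CH2Cl2, 0 °C → rt
Reagents that add atoms: none
Why: Steglich esterification (carbodiimide activation, acyl transfer through the acylpyridinium) acylates the neopentylic secondary alcohol with retention at C5, and catalytic DMAP without added amine base at low temperature is chosen so that the α-stereocenter of the acid is not epimerised through a ketene.

**Compound list**

1 | isobutyraldehyde | CC(C)C=O | starting material
2 | tert-butyl bromoacetate | CC(C)(C)OC(=O)CBr | starting material
3 | 1-(2-methylprop-1-en-1-yl)pyrrolidine | CC(C)=CN1CCCC1 | intermediate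
4 | 1-(4-tert-butoxy-2,2-dimethyl-4-oxobutylidene)pyrrolidinium bromide | CC(C)(C)OC(=O)CC(C)(C)C=[N+]1CCCC1.[Br-] | intermediate
5 | tert-butyl 3,3-dimethyl-4-oxobutanoate | CC(C)(C)OC(=O)CC(C)(C)C=O | intermediate
6 | tert-butyl (4R)-4-[bis(isopinocampheyl)boryloxy]-3,3-dimethylhept-6-enoate | CC(C)(C)OC(=O)CC(C)(C)[C@H](OB([C@H]1C[C@H]2C[C@@H]([C@@H]1C)C2(C)C)[C@H]1C[C@H]2C[C@@H]([C@@H]1C)C2(C)C)CC=C | intermediate
7 | tert-butyl (4R)-4-hydroxy-3,3-dimethylhept-6-enoate | CC(C)(C)OC(=O)CC(C)(C)[C@H](O)CC=C | intermediate
8 | tert-butyl (4R)-4-(tert-butyldimethylsilyloxy)-3,3-dimethylhept-6-enoate | CC(C)(C)OC(=O)CC(C)(C)[C@H](O[Si](C)(C)C(C)(C)C)CC=C | intermediate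
9 | tert-butyl (4R)-4-(tert-butyldimethylsilyloxy)-3,3-dimethyl-5-(1,2,4-trioxolan-3-yl)pentanoate | CC(C)(C)OC(=O)CC(C)(C)[C@H](O[Si](C)(C)C(C)(C)C)CC1OCOO1 | intermediate
10 | tert-butyl (4R)-4-(tert-butyldimethylsilyloxy)-3,3-dimethyl-6-oxohexanoate | CC(C)(C)OC(=O)CC(C)(C)[C@H](O[Si](C)(C)C(C)(C)C)CC=O | intermediate
11 | tert-butyl (4R,6Z)-4-(tert-butyldimethylsilyloxy)-7-iodo-3,3-dimethyloct-6-enoate | CC(C)(C)OC(=O)CC(C)(C)[C@H](O[Si](C)(C)C(C)(C)C)C/C=C(/C)I | intermediate
12 | lithium enolate of 11 | CC(C)(C)OC(O[Li])=CC(C)(C)[C@H](O[Si](C)(C)C(C)(C)C)C/C=C(/C)I | intermediate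
13 | lithium dienolate of 14 (C1=C(OLi)O-t-Bu) | CC(C)(C)OC(O[Li])=C1C(C)=CC[C@@H](O[Si](C)(C)C(C)(C)C)C1(C)C | intermediate
14 | tert-butyl (1S,5R)-5-(tert-butyldimethylsilyloxy)-2,6,6-trimethylcyclohex-2-ene-1-carboxylate | CC(C)(C)OC(=O)[C@H]1C(C)=CC[C@@H](O[Si](C)(C)C(C)(C)C)C1(C)C | intermediate
15 | [(1S,5R)-5-(tert-butyldimethylsilyloxy)-2,6,6-trimethylcyclohex-2-en-1-yl]methanol | OC[C@H]1C(C)=CC[C@@H](O[Si](C)(C)C(C)(C)C)C1(C)C | intermediate
16 | umbelliferone (7-hydroxy-2H-chromen-2-one) | O=c1ccc2ccc(O)cc2o1 | starting material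
17 | 7-{[(1S,5R)-5-(tert-butyldimethylsilyloxy)-2,6,6-trimethylcyclohex-2-en-1-yl]methoxy}-2H-chromen-2-one | O=c1ccc2ccc(OC[C@H]3C(C)=CC[C@@H](O[Si](C)(C)C(C)(C)C)C3(C)C)cc2o1 | intermediate
18 | 7-{[(1S,5R)-5-hydroxy-2,6,6-trimethylcyclohex-2-en-1-yl]methoxy}-2H-chromen-2-one | O=c1ccc2ccc(OC[C@H]3C(C)=CC[C@@H](O)C3(C)C)cc2o1 | intermediate
19 | (R)-2-methylbutanoic acid | CC[C@@H](C)C(=O)O | starting material
20 | (1R,5S)-4,6,6-trimethyl-5-{[(2-oxo-2H-chromen-7-yl)oxy]methyl}cyclohex-3-en-1-yl (2R)-2-methylbutanoate | CC[C@@H](C)C(=O)O[C@@H]1CC=C(C)[C@H](COc2ccc3ccc(=O)oc3c2)C1(C)C | target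

**Step count**

Total: 10 steps. Longest linear sequence: 10 steps, from isobutyraldehyde 1; umbelliferone 16 and acid 19 enter as purchased.

**Steps most likely to fail**

Step 6. The protonation of dienolate 13 may show poor facial selectivity, or re-enolisation may stay incomplete so that C1 is decided in the reductive elimination, and the C1 epimer would then form. Prolonged contact with base may also move the alkene into conjugation, and the amide base may dehydroiodinate the vinyl iodide before oxidative addition. The fallback sets out from 11 and ties the carboxyl to the C5 oxygen before the ring closure. Aqueous CF3CO2H in CH2Cl2 at rt removes the tert-butyl ester and the silyl ether, and the γ-hydroxy acid closes to (5R)-5-[(2Z)-3-iodobut-2-en-1-yl]-4,4-dimethyloxolan-2-one F1. The same palladium enolate alkenylation (Pd2(dba)3, P(t-Bu)3, LiN(SiMe3)2, toluene) on the lactone enolate then closes the carbocycle as the bridged lactone (1S,5R)-2,8,8-trimethyl-6-oxabicyclo[3.2.1]oct-2-en-7-one F2. In F2 the one-atom C6 bridge allows only the cis arrangement at C1 and C5, and the bridgehead C1–H can no longer be enolised. LiAlH4 in THF opens the lactone to the diol [(1S,5R)-5-hydroxy-2,6,6-trimethylcyclohex-2-en-1-yl]methanol F3. A Mitsunobu reaction of F3 with 16 should touch only the primary hydroxyl, the secondary one being neopentylic, and gives 18, where the route is rejoined.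

Step 5. The oxaphosphetane-forming addition may lose Z selectivity, the basic ylide may enolise the β-silyloxy aldehyde and cause β-elimination, and iodine transfer between phosphorus species may lower the amount of active ylide. The fallback sets out from 10 and builds the halide from a 1,1-dibromoalkene. Corey–Fuchs dibromo-olefination (CBr4, PPh3, 2,6-lutidine, CH2Cl2, 0 °C) gives tert-butyl (4R)-7,7-dibromo-4-(tert-butyldimethylsilyloxy)-3,3-dimethylhept-6-enoate F4. A trans-selective Negishi monomethylation (MeZnCl, PdCl2(DPEphos) cat., THF, 0 °C → rt) follows, in which zerovalent palladium inserts into the less hindered C–Br bond trans to the chain. It gives tert-butyl (4R,6Z)-7-bromo-4-(tert-butyldimethylsilyloxy)-3,3-dimethyloct-6-enoate F5, with bromine cis to the chain. F5 is cyclised under the conditions of step 6 and comes back to the route at 14.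

Step 8. Displacement of the oxyphosphonium at the β-branched CH2, which sits next to quaternary C6, may be slow, so that the hydrazide is alkylated or the activated alcohol eliminates. The fallback sets out from 15 and forms the aryl–O bond instead of the alkyl–O bond. A palladium-catalysed C–O cross-coupling of 15 with commercial 7-bromo-2H-chromen-2-one (O=c1ccc2ccc(Br)cc2o1; [Pd(allyl)Cl]2, t-BuBrettPhos, Cs2CO3, toluene, 80 °C) gives 17 directly, with no substitution at the hindered carbon.

**Further compounds**

F1 | step 6 | (5R)-5-[(2Z)-3-iodobut-2-en-1-yl]-4,4-dimethyloxolan-2-one | O=C1CC(C)(C)[C@@H](C/C=C(/C)I)O1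
F2 | step 6 | (1S,5R)-2,8,8-trimethyl-6-oxabicyclo[3.2.1]oct-2-en-7-one | O=C1O[C@@H]2CC=C(C)[C@H]1C2(C)C
F3 | step 6 | [(1S,5R)-5-hydroxy-2,6,6-trimethylcyclohex-2-en-1-yl]methanol | OC[C@H]1C(C)=CC[C@@H](O)C1(C)C
F4 | step 5 | tert-butyl (4R)-7,7-dibromo-4-(tert-butyldimethylsilyloxy)-3,3-dimethylhept-6-enoate | CC(C)(C)OC(=O)CC(C)(C)[C@H](O[Si](C)(C)C(C)(C)C)CC=C(Br)Br
F5 | step 5 | tert-butyl (4R,6Z)-7-bromo-4-(tert-butyldimethylsilyloxy)-3,3-dimethyloct-6-enoate | CC(C)(C)OC(=O)CC(C)(C)[C@H](O[Si](C)(C)C(C)(C)C)C/C=C(/C)Br
F0 | step 8 | none | none
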